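I began from amounts: the blue flask and the red run carry the same 0.90 equiv of J but differ in the Q charged, 0.24 M against 0.16 M.

| flask | Q | J | remark | time |
|---|---|---|---|---|
| blue | 0.24 M | 0.90 equiv | the very flask that is asked about, followed so far |  |
| red | 0.16 M | 0.90 equiv | run made earlier |  |
| flask | 0.24 M | 0.900 equiv |  | 5.0 min |

| run | time / s | Q / % | L / % | E / % |
|---|---|---|---|---|
| blue | 25.0 | 98.4 | 0.4 | 0 |
| blue | 50.0 | 97.1 | 2.6 | 1.3 |
| blue | 60.0 | 94.8 | 3.7 | 1.7 |
| blue | 90.0 | 92.1 | 2.7 | 2.8 |
| red | 30.0 | 93.9 | 2.0 | 1.2 |
| red | 60.0 | 94.2 | 4.4 | 1.5 |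
| red | 90.0 | 86.7 | 7.2 | 2.5 |
| red | 120 | 84.6 | 7.3 | 4.8 |

(each reading ± 1 percentage point)

- as a solid, counted per litre of solution: Q
- the numbers in the tables scatter by 1 percentage point (one standard deviation)
- at the start none of Q is in solution

* how much Q there is at 5.0 min, in percent of the Q charged (only what is still solid)
* how much L there is at 5.0 min, in percent of the Q charged
* how much E there is at 5.0 min, in percent of the Q charged

At 90.0 s the blue solid stood at 92.1% and the red at 86.7%, so the red run had lost the larger share of its charge. In moles per litre the gap nearly closes: blue had lost 0.0190 M and red 0.0213 M. Taken at each run's last reading, the loss was 2.11 × 10⁻⁴ M s⁻¹ in blue and 2.05 × 10⁻⁴ M s⁻¹ in red. That difference is worth 0.2 percentage points in blue, less than the scatter of 1 point. Their mean, 2.08 × 10⁻⁴ M s⁻¹, I carried as the feed, the moles of Q leaving the solid per litre and second, a zero-order supply. The red percentages fall faster because the same feed draws on a smaller charge.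

For the blue flask at 5.0 min, I reckoned a loss by the feed of 0.0624 M, which put Q at 74.0%. I put that answer back in: 0.178 M of solid remained in that estimate, and two J per mole lost would take 0.125 M of the 0.216 M of J charged, so the second round kept the same feed. The forecast gave 76% of Q, 8% of L and 14% of E, holding that "the flux in molarity does not depend on loading or on J"; its Q lies 2 points above mine.

The blue flask gave 72.8% of Q, 6.19% of L and 17.7% of E, each within the forecast's margin.

    X + J → L (k = 0.260 L mol⁻¹ s⁻¹)
    J + L → E (k = 0.0950 L mol⁻¹ s⁻¹)
    J + L → G (k = 0.00300 L mol⁻¹ s⁻¹)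
    Q ⇌ X, rate k4*(cs4 - [X]) while solid is left; crystals form when [X] > cs4 (solubility = 0.160 M, k = 0.00140 s⁻¹)

Here X is dissolved Q. With no X present, the dissolving rate is 2.24 × 10⁻⁴ M s⁻¹, and at 5.00 min the blue flask held 0.00666 M of X against a saturation of 0.16 M, at which the rate law gives a value 4.16% lower. For the neighbour charged with 0.096 M of Q, read at the same time, the feed reckons the same loss of 0.0624 M, which gives 35.0% of its charge as solid. Its X reached 0.0191 M. That neighbour holds 34.8% of solid Q.

The readings come from a simulation from invented constants.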